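**Strategy**

The benzoquinone ring (C1=O, C2–OMe, C3–indolyl, C4=O, C5–prenyl, C6–indolyl) is assembled [3+3] from two 2-(indol-3-yl)propenoyl units, C2–C3–C4 and C5–C6–C1, by forming C1–C2 and C4–C5 in one operation. The feature exploited is that in each unit the carbonyl carbon and the carbon to be joined are 1,3-related through an indolyl-bearing sp2 carbon. Lithiated β-methoxyacrylate 13 (C2 nucleophile, C4 ester) adds to acylsilane 10 at C1; Brook rearrangement relays the charge through C6 to C5, which closes onto C4. The product is the fully substituted hydroquinone monosilyl ether 18; desilylation and air oxidation give the quinone.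

Key step: step 8

Remark: the target has no stereocentre. Alkene geometry matters only for 13 (E is needed so that lithium, and then C1, sits cis to the ester); for 9 and 10 it is erased in step 8, so the E/Z mixture is used.

**Route**

Step 1
Reactants: 1 indole
Product: 3 1-(1H-indol-3-yl)-2-(morpholin-4-yl)ethane-1,2-dione, via indol-3-ylglyoxylyl chloride 2 (not isolated)
Conditions: (COCl)2, Et2O, 0 °C; then morpholine (3 equiv), 0 °C to rt
Reagents that add atoms: oxalyl chloride O=C(Cl)C(Cl)=O; morpholine C1COCCN1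
Why: Indole is acylated at C3 by oxalyl chloride without catalyst (Friedel–Crafts acylation) and the acid chloride is amidated in the same flask.

Step 2
Reactants: 3 1-(1H-indol-3-yl)-2-(morpholin-4-yl)ethane-1,2-dione
Product: 4 1-(morpholin-4-yl)-2-[1-(triisopropylsilyl)-1H-indol-3-yl]ethane-1,2-dione
Conditions: NaH, THF, 0 °C; iPr3SiCl, 0 °C to rt
Reagents that add atoms: chlorotriisopropylsilane CC(C)[Si](Cl)(C(C)C)C(C)C
Why: N-silylation of the acidic 3-acylindole N–H; the bulky silyl group should later block C2 lithiation and tolerate ylide, silyllithium and amide base.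

Step 3
Reactants: 5 5-bromo-2-methylpent-2-ene; 6 triphenylphosphine
Product: 7 (4-methylpent-3-en-1-yl)triphenylphosphonium bromide
Conditions: MeCN, reflux
Reagents that add atoms: none
Why: SN2 quaternisation of the phosphine by the primary homoallylic bromide.

Step 4
Reactants: 4 1-(morpholin-4-yl)-2-[1-(triisopropylsilyl)-1H-indol-3-yl]ethane-1,2-dione; 7 (4-methylpent-3-en-1-yl)triphenylphosphonium bromide
Product: 9 6-methyl-1-(morpholin-4-yl)-2-[1-(triisopropylsilyl)-1H-indol-3-yl]hepta-2,5-dien-1-one (E/Z mixture at C2=C3), via phosphorus ylide 8 (not isolated)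
Conditions: NaN(SiMe3)2, THF, −78 to 0 °C; then 4, −78 °C to rt
Reagents that add atoms: none
Why: Wittig olefination of the ketone carbonyl of the α-keto amide by the non-stabilised ylide; the amide carbonyl should stay inert.

Step 5
Reactants: 9 6-methyl-1-(morpholin-4-yl)-2-[1-(triisopropylsilyl)-1H-indol-3-yl]hepta-2,5-dien-1-one
Product: 10 1-[dimethyl(phenyl)silyl]-6-methyl-2-[1-(triisopropylsilyl)-1H-indol-3-yl]hepta-2,5-dien-1-one (E/Z mixture)
Conditions: PhMe2SiLi, THF, −78 °C; aqueous NH4Cl
Reagents that add atoms: dimethylphenylsilyllithium [Li][Si](C)(C)c1ccccc1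
Why: Acyl substitution of a morpholine amide by a silyllithium (amide-to-acylsilane conversion); the chelated tetrahedral adduct should persist until the quench, so only one silyl group is delivered, and the hard silyllithium should prefer 1,2- over 1,4-addition.

Step 6
Reactants: 11 methyl (1H-indol-3-yl)(oxo)acetate
Product: 12 methyl oxo[1-(triisopropylsilyl)-1H-indol-3-yl]acetate
Conditions: NaH, THF, 0 °C; iPr3SiCl, 0 °C to rt
Reagents that add atoms: chlorotriisopropylsilane CC(C)[Si](Cl)(C(C)C)C(C)C
Why: N-silylation of the acidic 3-acylindole N–H, as in step 2.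

Step 7
Reactants: 12 methyl oxo[1-(triisopropylsilyl)-1H-indol-3-yl]acetate
Product: 13 methyl (2E)-3-methoxy-2-[1-(triisopropylsilyl)-1H-indol-3-yl]prop-2-enoate
Conditions: [Ph3PCH2OMe]Cl, NaN(SiMe3)2, THF, 0 °C to rt; chromatography (E isomer)
Reagents that add atoms: (methoxymethyl)triphenylphosphonium chloride COC[P+](c1ccccc1)(c1ccccc1)c1ccccc1.[Cl-]
Why: Wittig methoxymethylenation of the aryl glyoxylate ketone, the standard entry to 2-aryl-3-methoxyacrylates; the E isomer (vinyl H cis to CO2Me) is separated and the Z isomer can be equilibrated (cat. I2, light) and recycled.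

Step 8
Reactants: 13 methyl (2E)-3-methoxy-2-[1-(triisopropylsilyl)-1H-indol-3-yl]prop-2-enoate; 10 1-[dimethyl(phenyl)silyl]-6-methyl-2-[1-(triisopropylsilyl)-1H-indol-3-yl]hepta-2,5-dien-1-one
Product: 18 4-{[dimethyl(phenyl)silyl]oxy}-3-methoxy-6-(3-methylbut-2-en-1-yl)-2,5-bis[1-(triisopropylsilyl)-1H-indol-3-yl]phenol, via vinyllithium 14 (not isolated), via lithium α-silyl alkoxide 15 (not isolated), via siloxy trienolate 16 (not isolated), via cyclohexadienone 17 (not isolated)
Conditions: LiN(iPr)2 (1.1 equiv), THF, −95 °C; then 10, −95 to −40 °C, then rt; aqueous NH4Cl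
Reagents that add atoms: none
Why: Proposed new method: Ester-directed β-lithiation of 13 (lithium cis to CO2Me, with retention) gives 14, whose 1,2-addition to the highly electrophilic acylsilane carbonyl of 10 forms C1–C2 (15); 1,2-Brook rearrangement, driven by a carbanion that is allylic on both sides and vinylogous to the ester, gives siloxy trienolate 16, in which the charge is relayed through C6 to C5. C5 then acylates the ester carbon C4 (6-exo-trig acylation with the enolate double bond inside the forming ring, equally a disrotatory six-electron electrocyclisation of the 1-oxido-triene), loss of LiOMe gives 17, and the methoxide enolises 17 irreversibly to the aromatic phenoxide of 18. The closest known reaction type is the Brook-rearrangement-mediated [3+2] annulation of acryloylsilanes with ketone enolates, where the same siloxyallyl anion closes onto a ketone; here the internal electrophile is an ester and the ring is six-membered. The only ring closed is the future quinone ring, and the stereocentres of 15 and 17 are transient and vanish on aromatisation. The step needs 1,2-addition over 1,4-addition and over γ-deprotonation of 10 (secured by the hard chelated vinyllithium at −95 °C and the acylsilane electrophilicity) and Brook shift faster than lactonisation of alkoxide 15 onto the cis ester (secured by the doubly allylic carbanion stabilisation and the hindered tertiary alkoxide). Head-to-tail regiochemistry is fixed because 10 carries only an electrophile and 13 only a nucleophile until the Brook shift, and C2 lithiation of the indoles is blocked by the N-silyl groups.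

Step 9
Reactants: 18 4-{[dimethyl(phenyl)silyl]oxy}-3-methoxy-6-(3-methylbut-2-en-1-yl)-2,5-bis[1-(triisopropylsilyl)-1H-indol-3-yl]phenol
Product: 20 2,5-di(1H-indol-3-yl)-3-methoxy-6-(3-methylbut-2-en-1-yl)cyclohexa-2,5-diene-1,4-dione, via hydroquinone 19 (not isolated)
Conditions: Bu4NF, AcOH, THF, 0 °C to rt; then air (O2), rt
Reagents that add atoms: none
Why: Fluoride should cleave the aryl O–Si and both indole N–Si bonds, and the electron-rich hydroquinone is expected to autoxidise to the quinone under the mildly basic conditions (desilylation followed by hydroquinone oxidation).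

**Compound list**

1 | indole | c1ccc2[nH]ccc2c1 | starting material
2 | indol-3-ylglyoxylyl chloride | O=C(Cl)C(=O)c1c[nH]c2ccccc12 | intermediate
3 | 1-(1H-indol-3-yl)-2-(morpholin-4-yl)ethane-1,2-dione | O=C(C(=O)N1CCOCC1)c1c[nH]c2ccccc12 | intermediate
4 | 1-(morpholin-4-yl)-2-[1-(triisopropylsilyl)-1H-indol-3-yl]ethane-1,2-dione | O=C(C(=O)N1CCOCC1)c1cn([Si](C(C)C)(C(C)C)C(C)C)c2ccccc12 | intermediate
5 | 5-bromo-2-methylpent-2-ene | CC(C)=CCCBr | starting material
6 | triphenylphosphine | c1ccc(cc1)P(c1ccccc1)c1ccccc1 | starting material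
7 | (4-methylpent-3-en-1-yl)triphenylphosphonium bromide | CC(C)=CCC[P+](c1ccccc1)(c1ccccc1)c1ccccc1.[Br-] | intermediate
8 | (4-methylpent-3-en-1-ylidene)triphenylphosphorane | CC(C)=CCC=P(c1ccccc1)(c1ccccc1)c1ccccc1 | intermediate
9 | 6-methyl-1-(morpholin-4-yl)-2-[1-(triisopropylsilyl)-1H-indol-3-yl]hepta-2,5-dien-1-one (E/Z mixture at C2=C3) | CC(C)=CCC=C(C(=O)N1CCOCC1)c1cn([Si](C(C)C)(C(C)C)C(C)C)c2ccccc12 | intermediate
10 | 1-[dimethyl(phenyl)silyl]-6-methyl-2-[1-(triisopropylsilyl)-1H-indol-3-yl]hepta-2,5-dien-1-one (E/Z mixture at C2=C3) | CC(C)=CCC=C(C(=O)[Si](C)(C)c1ccccc1)c1cn([Si](C(C)C)(C(C)C)C(C)C)c2ccccc12 | intermediate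
11 | methyl (1H-indol-3-yl)(oxo)acetate | COC(=O)C(=O)c1c[nH]c2ccccc12 | starting material
12 | methyl oxo[1-(triisopropylsilyl)-1H-indol-3-yl]acetate | COC(=O)C(=O)c1cn([Si](C(C)C)(C(C)C)C(C)C)c2ccccc12 | intermediate
13 | methyl (2E)-3-methoxy-2-[1-(triisopropylsilyl)-1H-indol-3-yl]prop-2-enoate | CO/C=C(/C(=O)OC)c1cn([Si](C(C)C)(C(C)C)C(C)C)c2ccccc12 | intermediate
14 | methyl 3-lithio-3-methoxy-2-[1-(triisopropylsilyl)-1H-indol-3-yl]prop-2-enoate (lithium cis to CO2Me) | CO/C([Li])=C(/C(=O)OC)c1cn([Si](C(C)C)(C(C)C)C(C)C)c2ccccc12 | intermediate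
15 | lithium alkoxide from addition of 14 to the carbonyl of 10 (racemic at the carbinol carbon; ester cis to the carbinol carbon) | CO/C(=C(/C(=O)OC)c1cn([Si](C(C)C)(C(C)C)C(C)C)c2ccccc12)C(O[Li])([Si](C)(C)c1ccccc1)C(=CCC=C(C)C)c1cn([Si](C(C)C)(C(C)C)C(C)C)c2ccccc12 | intermediate
16 | siloxy trienolate after Brook shift, drawn as the lithium ester enolate (delocalised, geometry not fixed) | COC(O[Li])=C(c1cn([Si](C(C)C)(C(C)C)C(C)C)c2ccccc12)C(OC)=C(O[Si](C)(C)c1ccccc1)C(=CCC=C(C)C)c1cn([Si](C(C)C)(C(C)C)C(C)C)c2ccccc12 | intermediate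
17 | 4-{[dimethyl(phenyl)silyl]oxy}-3-methoxy-6-(3-methylbut-2-en-1-yl)-2,5-bis[1-(triisopropylsilyl)-1H-indol-3-yl]cyclohexa-2,4-dien-1-one (racemic at C6) | COC1=C(c2cn([Si](C(C)C)(C(C)C)C(C)C)c3ccccc23)C(=O)C(CC=C(C)C)C(c2cn([Si](C(C)C)(C(C)C)C(C)C)c3ccccc23)=C1O[Si](C)(C)c1ccccc1 | intermediate
18 | 4-{[dimethyl(phenyl)silyl]oxy}-3-methoxy-6-(3-methylbut-2-en-1-yl)-2,5-bis[1-(triisopropylsilyl)-1H-indol-3-yl]phenol | COc1c(O[Si](C)(C)c2ccccc2)c(-c2cn([Si](C(C)C)(C(C)C)C(C)C)c3ccccc23)c(CC=C(C)C)c(O)c1-c1cn([Si](C(C)C)(C(C)C)C(C)C)c2ccccc12 | intermediate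
19 | 2,5-di(1H-indol-3-yl)-3-methoxy-6-(3-methylbut-2-en-1-yl)benzene-1,4-diol | COc1c(O)c(-c2c[nH]c3ccccc23)c(CC=C(C)C)c(O)c1-c1c[nH]c2ccccc12 | intermediate
20 | 2,5-di(1H-indol-3-yl)-3-methoxy-6-(3-methylbut-2-en-1-yl)cyclohexa-2,5-diene-1,4-dione | COC1=C(c2c[nH]c3ccccc23)C(=O)C(CC=C(C)C)=C(c2c[nH]c3ccccc23)C1=O | target

**Step count and risks**

Total step count: 9. Longest linear sequence: 6 steps (steps 1, 2, 4, 5, 8, 9).

Steps most likely to fail:

Step 8 (proposed new method). The alkoxide 15 may lactonise onto the cis ester before the Brook shift. The vinyllithium may deprotonate the doubly allylic CH2 of 10 or add 1,4. The delocalised anion 16 may fail to acylate its own conjugated ester and simply be protonated on work-up. The fallback uses known chemistry and gives up the annulation in favour of substitution on a preformed quinone. It sets out from indole 1 and comes back at target 20. Acid-promoted double conjugate addition of 1 to 2,5-dichloro-1,4-benzoquinone, with DDQ re-oxidation after each addition, should give 2,5-dichloro-3,6-di(1H-indol-3-yl)cyclohexa-2,5-diene-1,4-dione F1. One equivalent of NaOMe in MeOH/THF should replace one vinylogous acyl chloride to give 2-chloro-3,6-di(1H-indol-3-yl)-5-methoxycyclohexa-2,5-diene-1,4-dione F2. Stille coupling of the remaining C–Cl bond with tributyl(3-methylbut-2-en-1-yl)stannane and Pd(PPh3)4 in dioxane should give 20.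

Step 5. The silyllithium may add in conjugate fashion to the dienamide, or the tetrahedral adduct may collapse early and take up a second silyl group. The fallback sets out from 9 and comes back at 10. Partial reduction of the morpholine amide with Cp2Zr(H)Cl in THF should give 6-methyl-2-[1-(triisopropylsilyl)-1H-indol-3-yl]hepta-2,5-dienal F3. 1,2-Addition of PhMe2SiLi at −78 °C should give the racemic α-silyl allylic alcohol 1-[dimethyl(phenyl)silyl]-6-methyl-2-[1-(triisopropylsilyl)-1H-indol-3-yl]hepta-2,5-dien-1-ol F4. Swern oxidation (oxalyl chloride, DMSO, Et3N, −78 °C) should give acylsilane 10.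

Step 4. Olefination of the ketone, which is deactivated as a vinylogous amide, may be sluggish, and the ylide may attack the N–Si bond. The fallback sets out from 4 and comes back at 9. The Grignard reagent made from bromide 5 and Mg in THF should add to the ketone carbonyl of 4 at −78 °C to give racemic 2-hydroxy-6-methyl-1-(morpholin-4-yl)-2-[1-(triisopropylsilyl)-1H-indol-3-yl]hept-5-en-1-one F5. Dehydration of this tertiary indolyl carbinol with Burgess reagent (benzene, 50 °C) can only eliminate toward the chain CH2 and should give 9.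

Further compounds
F1 | step 8 | 2,5-dichloro-3,6-di(1H-indol-3-yl)cyclohexa-2,5-diene-1,4-dione | O=C1C(Cl)=C(c2c[nH]c3ccccc23)C(=O)C(Cl)=C1c1c[nH]c2ccccc12
F2 | step 8 | 2-chloro-3,6-di(1H-indol-3-yl)-5-methoxycyclohexa-2,5-diene-1,4-dione | COC1=C(c2c[nH]c3ccccc23)C(=O)C(Cl)=C(c2c[nH]c3ccccc23)C1=O
F3 | step 5 | 6-methyl-2-[1-(triisopropylsilyl)-1H-indol-3-yl]hepta-2,5-dienal | CC(C)=CCC=C(C=O)c1cn([Si](C(C)C)(C(C)C)C(C)C)c2ccccc12
F4 | step 5 | 1-[dimethyl(phenyl)silyl]-6-methyl-2-[1-(triisopropylsilyl)-1H-indol-3-yl]hepta-2,5-dien-1-ol (racemic) | CC(C)=CCC=C(C(O)[Si](C)(C)c1ccccc1)c1cn([Si](C(C)C)(C(C)C)C(C)C)c2ccccc12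
F5 | step 4 | 2-hydroxy-6-methyl-1-(morpholin-4-yl)-2-[1-(triisopropylsilyl)-1H-indol-3-yl]hept-5-en-1-one (racemic) | CC(C)=CCCC(O)(C(=O)N1CCOCC1)c1cn([Si](C(C)C)(C(C)C)C(C)C)c2ccccc12
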